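The readings are calculated from invented constants, and the scatter is random.

43 percentage points of the starting material left the north-east run between 6.00 h and 20.0 h, and the reckoning for a 40 h flask starts from that difference.

| flask | starting material | solid reagent | free catalyst | added ligand | remark | time |
|---|---|---|---|---|---|---|
| north-east | 0.15 M | 0.30 M | 21 mM | 120 mM | run made earlier |  |
| south-west | 0.15 M | 0.30 M | 38 mM | 120 mM | run made earlier |  |
| north | 0.15 M | 0.30 M | 44 mM | 120 mM | run made earlier |  |
| Saturday's | 0.15 M | 0.300 M | 30 mM | 120 mM |  | 40 h |
| Friday's | 0.15 M | 0.300 M | 36 mM | 120 mM |  | 40 h |
| Thursday's | 0.15 M | 0.300 M | 43 mM | 120 mM |  | 40 h |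

| run | time / h | target / % | side product / % | starting material / % | catalyst intermediate A / % |
|---|---|---|---|---|---|
| north-east | 1.50 | 3 | 0 | 92 | 7 |
| north-east | 3.00 | 1 | 0 | 91 | 5 |
| north-east | 6.00 | 8 | 2 | 86 | 5 |
| north-east | 10.0 | 20 | 2 | 76 | 4 |
| north-east | 20.0 | 44 | 14 | 43 | 4 |
| south-west | 1.50 | 3 | 4 | 89 | 10 |
| south-west | 3.00 | 3 | 0 | 84 | 6 |
| south-west | 6.00 | 15 | 0 | 78 | 12 |
| south-west | 10.0 | 28 | 5 | 63 | 11 |
| south-west | 20.0 | 56 | 13 | 31 | 1 |
| north | 1.50 | 1 | 0 | 88 | 14 |
| north | 3.00 | 5 | 2 | 82 | 9 |
| north | 6.00 | 16 | 0 | 71 | 13 |
| north | 10.0 | 27 | 6 | 56 | 11 |
| north | 20.0 | 57 | 10 | 29 | 3 |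

(each reading ± 2 percentage points)

- percent here means starting material units held: one side product counts as two
- solid reagent is a solid; its amount is given per volume of the solution
- at the start none of the solid reagent is in solution

- which of these there is most of at the end, counted by the starting material in it, Saturday's (starting material / target / catalyst intermediate A / side product)
- which of these there is most of at the end, counted by the starting material in it, Friday's (starting material / target / catalyst intermediate A / side product)
- which of these there is most of at the end, counted by the starting material in it, Thursday's (starting material / target / catalyst intermediate A / side product)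
- the largest of these amounts at the end, in percent of the starting material charged, Saturday's
- the largest of these amounts at the end, in percent of the starting material charged, Friday's
- the largest of these amounts at the end, in percent of the starting material charged, Thursday's

A first-order decay slows as its reactant falls, but this one did not: the run lost 10 points over the first 4.00 h of that stretch and 33 points over the next 10.0 h. So freeze the loss as a straight line. On that line the 43% still there at 20.0 h lasts another 14.0 h, which brings the line for the north-east run to zero at 34.0 h, earlier than the asked time. Saturday's flask has 30 mM of free catalyst against 21 mM there, and the south-west run, with 38 mM, held 31% at 20.0 h. Saturday's, Friday's and Thursday's flasks each hold more free catalyst than the north-east run, so as an estimate I count their whole charge as turned into target or side product. A straight line has no tail, so this estimate errs on the high side.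

The question then becomes how the reacted material divides. Call s the side share: of the starting material standing as target or side product, the fraction in side product, with one side product counted as two. What remains, one minus s, is the selectivity. The last readings give s = 24.1% in the north-east run, 18.8% in the south-west run and 14.9% in the north run, so in these readings it falls from run to run as free catalyst rises. Each rests on one pair of readings, each with a scatter of 2 points.

Saturday's 30 mM lies midway between the first two loadings, so I take their mean, s = 21.5%, and freeze it. Friday's sits beside the south-west run and Thursday's beside the north run. My target figures are therefore 78.5% for Saturday's, 81.2% for Friday's and 85.1% for Thursday's.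

The forecast reads “Target therefore dominates all three runs”, at 70%, 73% and 75%, which is below my figures .

Saturday's ends with target largest at 75.4%, Friday's with target at 78.3%, Thursday's with target at 80.6%.

    starting material + free catalyst ⇌ catalyst intermediate A (K = 11.0 M⁻¹, k = 0.00580 M⁻¹ s⁻¹)
    free catalyst + added ligand ⇌ idle complex (K = 7.10 M⁻¹, k = 0.00310 M⁻¹ s⁻¹)
    catalyst intermediate B → free catalyst + target (k = 0.00580 s⁻¹)
    solid reagent ⇌ partner, rate k4*(cs4 - [partner]) while solid is left; crystals form when [partner] > cs4 (solubility = 0.130 M, k = 1.80 × 10⁻⁵ s⁻¹)
    partner + catalyst intermediate A ⇌ catalyst intermediate B (K = 3.40 M⁻¹, k = 0.00540 M⁻¹ s⁻¹)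
    starting material + target → side product (k = 4.50 × 10⁻⁵ M⁻¹ s⁻¹)

Saturday's flask still holds 3.3% of its starting material at 40.0 h. Target and side product in Saturday's flask together stand at 96.3%, and the frozen s of 21.5% leaves 75.6% of the charge as target, against 75.4% in that flask. With 0.073 M of free catalyst in Thursday's recipe, target reaches 85.5% and side product 14.4%, so s there is 14.4%, below the 21.5% frozen for Saturday's.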